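## Retrosynthetic overview

1. The target is a meso bis-aldol. Each ring is opened at the bond between the ketone α-carbon and the carbinol carbon (the presumed biosynthetic aldol), giving one acyclic C30 bis(enone)–bis(Z-enal) with the oxidised-squalene skeleton.
2. Each ring is closed by conjugate hydride transfer to an enone followed by intramolecular aldol onto the Z-enal. Ring A is closed first with one catalyst enantiomer, ring B second with the other, which gives the meso relationship.
3. The tetracarbonyl precursor comes, by reduction and re-oxidation, from a diester–dienone made by two E-selective Wittig reactions of a dialdehyde diester with a keto ylide.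
4. The dialdehyde diester comes from two Z-selective Still–Gennari olefinations of succinaldehyde, which fix both future exocyclic alkene geometries before any ring exists.
5. Starting materials: Still–Gennari reagent, 3-bromo-1,1-dimethoxypropane, 2,5-dimethoxytetrahydrofuran, 4-methylpent-3-enoic acid, ethyltriphenylphosphonium bromide.

Assumption 1: the SMILES given is the meso (centrosymmetric) diastereomer, with ring A (1R,2S), ring B (1S,2R), both exocyclic alkenes Z and OH cis to the acyl group in each ring, so it has no enantiomer and the task is to make the two rings with opposite handedness.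

Assumption 2: BINAPO, 2,2'-bis(diphenylphosphoryl)-1,1'-binaphthyl, is used in each reductive aldol as the enantiomer that delivers the drawn ring. In the Mukaiyama aldol fallback, (R)-BINAPO is taken to give the (1R,2S) ring; if it gives the mirror-image ring, the same meso product results because the second ring is closed with the antipodal catalyst.

Assumption 3: two-fold (two-directional) steps are written as one transformation.

## Route

Step 1
Reactants: 1 methyl 2-[bis(2,2,2-trifluoroethoxy)phosphoryl]acetate (Still–Gennari reagent); 2 3-bromo-1,1-dimethoxypropane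
Product: 3 methyl 2-[bis(2,2,2-trifluoroethoxy)phosphoryl]-5,5-dimethoxypentanoate (racemic)
Conditions: NaH, DMF, 0 °C; then 2, NaI (cat.), 60 °C
Reagents that add atoms: none
Why: SN2 C-alkylation of the doubly stabilised phosphonoacetate anion (in situ Finkelstein activation by iodide); the acetal is inert to base, and the new stereocentre is racemic and is destroyed in step 3.

Step 2
Reactants: 4 2,5-dimethoxytetrahydrofuran (cis/trans mixture)
Product: 5 butanedial (succinaldehyde)
Conditions: H2O, 90 °C; distil off MeOH/H2O, then distil the product and use at once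
Reagents that add atoms: water, O
Why: Hydrolysis of the cyclic bis-acetal to the free 1,4-dialdehyde, driven by removal of methanol; no stereocentre is involved.

Step 3
Reactants: 3 methyl 2-[bis(2,2,2-trifluoroethoxy)phosphoryl]-5,5-dimethoxypentanoate (2.2 equiv); 5 butanedial
Product: 6 dimethyl (2Z,6Z)-2,7-bis(3,3-dimethoxypropyl)octa-2,6-dienedioate
Conditions: 3, KN(SiMe3)2, 18-crown-6, THF, −78 °C; then 5, −78 °C
Reagents that add atoms: none
Why: Two-fold Still–Gennari (Horner–Wadsworth–Emmons) olefination, in which the electron-poor bis(trifluoroethyl) phosphonate with a dissociated potassium counter-ion eliminates under kinetic control so that each new trisubstituted alkene has the ester cis to the CH2CH2 chain (2Z,6Z), the geometry later needed at both exocyclic alkenes.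

Step 4
Reactants: 6 dimethyl (2Z,6Z)-2,7-bis(3,3-dimethoxypropyl)octa-2,6-dienedioate
Product: 7 dimethyl (2Z,6Z)-2,7-bis(3-oxopropyl)octa-2,6-dienedioate
Conditions: 1 M HCl (aq), THF, 0 °C → rt
Reagents that add atoms: water, O
Why: Acid-catalysed acetal hydrolysis, under which the methyl esters are stable and the ester-conjugated Z-alkenes do not isomerise.

Step 5
Reactants: 8 4-methylpent-3-enoic acid; 9 ethyltriphenylphosphonium bromide (2.1 equiv)
Product: 12 6-methyl-2-(triphenylphosphoranylidene)hept-5-en-3-one, via acyl imidazolide 10 (not isolated), via ethylidene ylide 11 (not isolated)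
Conditions: 8, 1,1'-carbonyldiimidazole (CDI), THF, rt; added to 11 [from 9, KN(SiMe3)2 (2.0 equiv), THF, 0 °C] at −78 °C → rt
Reagents that add atoms: none
Why: C-acylation of a non-stabilised ylide (Bestmann transylidation), in which 11 attacks the acyl imidazolide at carbon faster than it enolises it and a second equivalent of 11 deprotonates the acylphosphonium salt to the stabilised keto ylide.

Step 6
Reactants: 7 dimethyl (2Z,6Z)-2,7-bis(3-oxopropyl)octa-2,6-dienedioate; 12 6-methyl-2-(triphenylphosphoranylidene)hept-5-en-3-one (2.5 equiv)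
Product: 13 dimethyl (2Z,6Z)-2,7-bis[(3E)-4,8-dimethyl-5-oxonona-3,7-dien-1-yl]octa-2,6-dienedioate
Conditions: toluene, 90 °C
Reagents that add atoms: none
Why: Two-fold Wittig olefination of the aliphatic aldehydes with an α-branched stabilised keto ylide, which gives the (E)-α-methyl enone (acyl trans to the chain) while the enoate esters stay inert under these neutral conditions.

Step 7
Reactants: 13 dimethyl (2Z,6Z)-2,7-bis[(3E)-4,8-dimethyl-5-oxonona-3,7-dien-1-yl]octa-2,6-dienedioate
Product: 14 (2Z,6Z)-2,7-bis[(3E)-5-hydroxy-4,8-dimethylnona-3,7-dien-1-yl]octa-2,6-diene-1,8-diol (mixture at the two secondary carbinols)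
Conditions: iBu2AlH (10 equiv), CH2Cl2, −78 → −20 °C; aq. potassium sodium tartrate
Reagents that add atoms: none
Why: Exhaustive iBu2AlH 1,2-reduction (esters to primary allylic alcohols, enones to secondary allylic alcohols) without change of alkene geometry; the esters cannot be taken to aldehydes selectively beside the ketones, so all four carbonyls are reduced and the two new carbinol centres are erased in step 8.

Step 8
Reactants: 14 (2Z,6Z)-2,7-bis[(3E)-5-hydroxy-4,8-dimethylnona-3,7-dien-1-yl]octa-2,6-diene-1,8-diol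
Product: 15 (2Z,6Z)-2,7-bis[(3E)-4,8-dimethyl-5-oxonona-3,7-dien-1-yl]octa-2,6-dienedial
Conditions: Dess–Martin periodinane (5 equiv), NaHCO3, CH2Cl2, 0 °C → rt
Reagents that add atoms: none
Why: Dess–Martin oxidation of all four allylic alcohols in one operation under bicarbonate buffering, which restores the (E)-enones and gives the (Z)-enals without Z-to-E isomerisation or migration of the β,γ-double bonds.

Step 9
Reactants: 15 (2Z,6Z)-2,7-bis[(3E)-4,8-dimethyl-5-oxonona-3,7-dien-1-yl]octa-2,6-dienedial
Product: 18 (2Z)-2-[(3E)-4,8-dimethyl-5-oxonona-3,7-dien-1-yl]-6-[(1Z,2S,3R)-2-hydroxy-3-methyl-3-(4-methylpent-3-enoyl)cyclohexylidene]hex-2-enal, via trichlorosilyl enolate 16 (not isolated), via trichlorosilyl aldolate 17 (not isolated)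
Conditions: HSiCl3 (1.0 equiv), BINAPO (10 mol %, enantiomer that gives the (1R,2S) ring), EtCN, −78 → −40 °C; sat. aq. NaHCO3
Reagents that add atoms: none
Why: Proposed new method: an intramolecular, one-terminus version of the known Lewis-base-catalysed HSiCl3 reductive aldol reaction of enones with aldehydes, in which the phosphine-oxide-activated silane delivers hydride to the β-carbon of the s-cis enone through a six-membered transition state (the Z-enal is held away from s-cis by its cis chain and its C=O is reduced more slowly), the resulting (Z)-trichlorosilyl enolate 16 closes ring A through a chair, silicon-bridged aldol transition state with the enolate CH2 arm axial and the enal residue equatorial so that OH ends up cis to the acyl group, the chiral catalyst on silicon fixes the absolute sense (1R,2S), and the single equivalent of hydride limits reaction to one terminus (statistical, at most about 50 % of 18 per pass, with 15 and doubly cyclised material separated and 15 recycled).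

Step 10
Reactants: 18 (2Z)-2-[(3E)-4,8-dimethyl-5-oxonona-3,7-dien-1-yl]-6-[(1Z,2S,3R)-2-hydroxy-3-methyl-3-(4-methylpent-3-enoyl)cyclohexylidene]hex-2-enal
Product: 21 1-[(1R,2S,3Z)-2-hydroxy-3-{4-[(1Z,2R,3S)-2-hydroxy-3-methyl-3-(4-methylpent-3-enoyl)cyclohexylidene]butylidene}-1-methylcyclohexyl]-4-methylpent-3-en-1-one (meso target), via trichlorosilyl enolate 19 (not isolated), via trichlorosilyl aldolate 20 (not isolated)
Conditions: HSiCl3 (3 equiv), BINAPO (10 mol %, enantiomer that gives the (1S,2R) ring), EtCN, −78 → −40 °C; sat. aq. NaHCO3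
Reagents that add atoms: none
Why: Proposed new method: the same reductive aldol cyclisation at the remaining terminus with the antipodal catalyst, where ring A is too remote to bias the closure, so this BINAPO enantiomer builds ring B through enolate 19 with the mirror-image (1S,2R) configuration and the same cis OH/acyl relationship, giving the meso compound (closest known reaction: the intermolecular HSiCl3/BINAPO reductive aldol of enones with aldehydes).

## Compound list

1 | methyl 2-[bis(2,2,2-trifluoroethoxy)phosphoryl]acetate | COC(=O)CP(=O)(OCC(F)(F)F)OCC(F)(F)F | starting material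
2 | 3-bromo-1,1-dimethoxypropane | COC(CCBr)OC | starting material
3 | methyl 2-[bis(2,2,2-trifluoroethoxy)phosphoryl]-5,5-dimethoxypentanoate (racemic) | COC(=O)C(CCC(OC)OC)P(=O)(OCC(F)(F)F)OCC(F)(F)F | intermediate
4 | 2,5-dimethoxytetrahydrofuran (cis/trans mixture) | COC1CCC(OC)O1 | starting material
5 | butanedial | O=CCCC=O | intermediate
6 | dimethyl (2Z,6Z)-2,7-bis(3,3-dimethoxypropyl)octa-2,6-dienedioate | COC(OC)CC/C(C(=O)OC)=C/CC/C=C(/CCC(OC)OC)C(=O)OC | intermediate
7 | dimethyl (2Z,6Z)-2,7-bis(3-oxopropyl)octa-2,6-dienedioate | O=CCC/C(C(=O)OC)=C/CC/C=C(/CCC=O)C(=O)OC | intermediate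
8 | 4-methylpent-3-enoic acid | CC(C)=CCC(=O)O | starting material
9 | ethyltriphenylphosphonium bromide | CC[P+](c1ccccc1)(c1ccccc1)c1ccccc1.[Br-] | starting material
10 | 1-(imidazol-1-yl)-4-methylpent-3-en-1-one (acyl imidazolide) | CC(C)=CCC(=O)n1ccnc1 | intermediate (not isolated)
11 | ethylidenetriphenylphosphorane | CC=P(c1ccccc1)(c1ccccc1)c1ccccc1 | intermediate (not isolated)
12 | 6-methyl-2-(triphenylphosphoranylidene)hept-5-en-3-one | CC(C)=CCC(=O)C(C)=P(c1ccccc1)(c1ccccc1)c1ccccc1 | intermediate
13 | dimethyl (2Z,6Z)-2,7-bis[(3E)-4,8-dimethyl-5-oxonona-3,7-dien-1-yl]octa-2,6-dienedioate | CC(C)=CCC(=O)/C(C)=C/CC/C(C(=O)OC)=C/CC/C=C(/CC/C=C(\C)C(=O)CC=C(C)C)C(=O)OC | intermediate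
14 | (2Z,6Z)-2,7-bis[(3E)-5-hydroxy-4,8-dimethylnona-3,7-dien-1-yl]octa-2,6-diene-1,8-diol (mixture at the secondary carbinols) | CC(C)=CCC(O)/C(C)=C/CC/C(CO)=C/CC/C=C(/CC/C=C(\C)C(O)CC=C(C)C)CO | intermediate
15 | (2Z,6Z)-2,7-bis[(3E)-4,8-dimethyl-5-oxonona-3,7-dien-1-yl]octa-2,6-dienedial | CC(C)=CCC(=O)/C(C)=C/CC/C(C=O)=C/CC/C=C(/CC/C=C(\C)C(=O)CC=C(C)C)C=O | intermediate
16 | (2Z,6Z)-2-[(4Z)-4,8-dimethyl-5-(trichlorosilyloxy)nona-4,7-dien-1-yl]-7-[(3E)-4,8-dimethyl-5-oxonona-3,7-dien-1-yl]octa-2,6-dienedial | CC(C)=CC/C(O[Si](Cl)(Cl)Cl)=C(\C)CCC/C(C=O)=C/CC/C=C(/CC/C=C(\C)C(=O)CC=C(C)C)C=O | intermediate (not isolated)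
17 | O-trichlorosilyl ether of 18 (ring A closed) | CC(C)=CCC(=O)[C@]1(C)CCC/C(=C/CC/C=C(/CC/C=C(\C)C(=O)CC=C(C)C)C=O)[C@@H]1O[Si](Cl)(Cl)Cl | intermediate (not isolated)
18 | (2Z)-2-[(3E)-4,8-dimethyl-5-oxonona-3,7-dien-1-yl]-6-[(1Z,2S,3R)-2-hydroxy-3-methyl-3-(4-methylpent-3-enoyl)cyclohexylidene]hex-2-enal | CC(C)=CCC(=O)[C@]1(C)CCC/C(=C/CC/C=C(/CC/C=C(\C)C(=O)CC=C(C)C)C=O)[C@@H]1O | intermediate
19 | (Z)-trichlorosilyl enolate of the remaining ketone of 18 | CC(C)=CCC(=O)[C@]1(C)CCC/C(=C/CC/C=C(/CCC/C(C)=C(\O[Si](Cl)(Cl)Cl)CC=C(C)C)C=O)[C@@H]1O | intermediate (not isolated)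
20 | ring-B O-trichlorosilyl ether of 21 | CC(C)=CCC(=O)[C@]1(C)CCC/C(=C/CC/C=C2/CCC[C@](C)(C(=O)CC=C(C)C)[C@@H]2O[Si](Cl)(Cl)Cl)[C@@H]1O | intermediate (not isolated)
21 | 1-[(1R,2S,3Z)-2-hydroxy-3-{4-[(1Z,2R,3S)-2-hydroxy-3-methyl-3-(4-methylpent-3-enoyl)cyclohexylidene]butylidene}-1-methylcyclohexyl]-4-methylpent-3-en-1-one (meso) | CC(C)=CCC(=O)[C@]1(C)CCC/C(=C/CC/C=C2/CCC[C@](C)(C(=O)CC=C(C)C)[C@@H]2O)[C@@H]1O | target

## Step count

Total steps: 10 (steps 2 and 5 are side-branch preparations).
Longest linear sequence: 8 (steps 1, 3, 4, 6, 7, 8, 9, 10).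

## Three steps most likely to fail

**Step 9.** The silane may reduce the enal instead of the enone, the α,α-disubstituted silyl enolate may be slow to cyclise, or the enantioselectivity may be low. The fallback moves the hydride transfer to a stage without aldehydes; it sets out from 13 and comes back at 21. Compound 13 is treated with Et3SiH and RhCl(PPh3)3 (1 mol %) in THF at 50 °C (1,4-hydrosilylation of both enones) to give dimethyl (2Z,6Z)-2,7-bis[(4Z)-4,8-dimethyl-5-(triethylsilyloxy)nona-4,7-dien-1-yl]octa-2,6-dienedioate F1. Reduction with iBu2AlH (CH2Cl2, −78 °C) gives the corresponding diol F2, and buffered Dess–Martin oxidation gives the dial F3, which carries two regio-defined silyl enol ethers and two Z-enals. Ring A is closed by a Lewis-base-activated Mukaiyama aldol reaction (SiCl4, 1.0 equiv, (R)-BINAPO or a chiral bis-phosphoramide, iPr2NEt, CH2Cl2, −78 °C) to give the mono-aldol that keeps one silyl enol ether F4. The same reaction with the antipodal catalyst closes ring B and gives 21. This aldol goes through an open transition state, so the cis OH/acyl outcome would have to be confirmed.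

**Step 10.** The free hydroxyl of 18 may consume the silane, or ring A may suffer retro-aldol or dehydration under chlorosilane conditions. The fallback sets out from 18 and comes back at 21. Et3SiCl and imidazole (DMF, 0 °C) give the triethylsilyl ether of 18 F5. The reductive aldol with HSiCl3 and the appropriate BINAPO enantiomer then gives the ring-A mono-triethylsilyl ether of the target F6, and HF·pyridine (THF, 0 °C) releases 21.

**Step 3.** The two-fold olefination may give insufficient Z,Z-selectivity, or succinaldehyde may not survive the base. The fallback replaces the phosphonate olefination by iodo-olefination and carbonylation; it sets out from 5 and comes back at 6. 4-Bromo-1,1-dimethoxybutane and PPh3 (MeCN, reflux) give (4,4-dimethoxybutyl)triphenylphosphonium bromide F7. Treatment with n-BuLi, then I2, then NaN(SiMe3)2 (THF, −78 °C) gives the α-iodo ylide (1-iodo-4,4-dimethoxybutylidene)triphenylphosphorane F8 (Stork–Zhao type). With 5 this gives (4Z,8Z)-4,9-diiodo-1,1,12,12-tetramethoxydodeca-4,8-diene F9, with iodine cis to the central chain. Methoxycarbonylation with Pd(PPh3)4 (CO 1 atm, MeOH, Et3N, DMF, 60 °C) replaces iodine by CO2Me with retention and gives 6.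

## Further compounds

F1 | step 9 | dimethyl (2Z,6Z)-2,7-bis[(4Z)-4,8-dimethyl-5-(triethylsilyloxy)nona-4,7-dien-1-yl]octa-2,6-dienedioate | CC(C)=CC/C(O[Si](CC)(CC)CC)=C(\C)CCC/C(C(=O)OC)=C/CC/C=C(/CCC/C(C)=C(\O[Si](CC)(CC)CC)CC=C(C)C)C(=O)OC
F2 | step 9 | (2Z,6Z)-2,7-bis[(4Z)-4,8-dimethyl-5-(triethylsilyloxy)nona-4,7-dien-1-yl]octa-2,6-diene-1,8-diol | CC(C)=CC/C(O[Si](CC)(CC)CC)=C(\C)CCC/C(CO)=C/CC/C=C(/CCC/C(C)=C(\O[Si](CC)(CC)CC)CC=C(C)C)CO
F3 | step 9 | (2Z,6Z)-2,7-bis[(4Z)-4,8-dimethyl-5-(triethylsilyloxy)nona-4,7-dien-1-yl]octa-2,6-dienedial | CC(C)=CC/C(O[Si](CC)(CC)CC)=C(\C)CCC/C(C=O)=C/CC/C=C(/CCC/C(C)=C(\O[Si](CC)(CC)CC)CC=C(C)C)C=O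
F4 | step 9 | (2Z)-2-[(4Z)-4,8-dimethyl-5-(triethylsilyloxy)nona-4,7-dien-1-yl]-6-[(1Z,2S,3R)-2-hydroxy-3-methyl-3-(4-methylpent-3-enoyl)cyclohexylidene]hex-2-enal | CC(C)=CCC(=O)[C@]1(C)CCC/C(=C/CC/C=C(/CCC/C(C)=C(\O[Si](CC)(CC)CC)CC=C(C)C)C=O)[C@@H]1O
F5 | step 10 | (2Z)-2-[(3E)-4,8-dimethyl-5-oxonona-3,7-dien-1-yl]-6-[(1Z,2S,3R)-3-methyl-3-(4-methylpent-3-enoyl)-2-(triethylsilyloxy)cyclohexylidene]hex-2-enal | CC(C)=CCC(=O)[C@]1(C)CCC/C(=C/CC/C=C(/CC/C=C(\C)C(=O)CC=C(C)C)C=O)[C@@H]1O[Si](CC)(CC)CC
F6 | step 10 | ring-A mono-O-triethylsilyl ether of 21 | CC(C)=CCC(=O)[C@]1(C)CCC/C(=C/CC/C=C2/CCC[C@](C)(C(=O)CC=C(C)C)[C@@H]2O)[C@@H]1O[Si](CC)(CC)CC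
F7 | step 3 | (4,4-dimethoxybutyl)triphenylphosphonium bromide | COC(OC)CCC[P+](c1ccccc1)(c1ccccc1)c1ccccc1.[Br-]
F8 | step 3 | (1-iodo-4,4-dimethoxybutylidene)triphenylphosphorane | COC(OC)CCC(I)=P(c1ccccc1)(c1ccccc1)c1ccccc1
F9 | step 3 | (4Z,8Z)-4,9-diiodo-1,1,12,12-tetramethoxydodeca-4,8-diene | COC(OC)CC/C(I)=C/CC/C=C(\I)CCC(OC)OC
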